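Selaginellin is the dehydrogenated form of a tris(aryl)methane, so its cyclohexa-2,5-dienone ring (C1 = carbonyl carbon, C4 = carbon on the central methine carbon) is treated as a latent 4-hydroxyphenyl ring and is built, not bought. A 2,4-dienoate on ring A is arylated 1,6 to a vinylketene silyl acetal whose ester carbon, Cα, Cβ and Cγ become C1, C6, C5 and C4. Diels–Alder addition of phenyl vinyl sulfoxide, an acetylene equivalent, supplies C2 and C3 and closes the ring through the bonds C1–C2 and C3–C4 in one operation; sulfoxide elimination aromatises. Ester reduction, deprotection and DDQ dehydrogenation then give the quinone methide.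

Key step: step 6

Remark: in the target the dienone ring and the remaining 4-hydroxyphenyl ring on the central carbon exchange roles by proton transfer, so dehydrogenation of 17 gives one compound whichever ring is drawn as the dienone. Compounds 3, 6, 8, 10 and 11 are taken as catalogue chemicals.

Step 1
Reactants: 1 methyl 4-bromo-2-hydroxybenzoate
Product: 2 methyl 4-bromo-3-formyl-2-hydroxybenzoate
Conditions: MgCl2, Et3N, paraformaldehyde, MeCN, reflux
Reagents that add atoms: paraformaldehyde (formaldehyde), C=O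
Why: The magnesium phenoxide-directed ortho-formylation (Casnati–Skattebøl type) can only attack C3, the one free position ortho to the hydroxyl group, because the other ortho position carries the ester.

Step 2
Reactants: 2 methyl 4-bromo-3-formyl-2-hydroxybenzoate; 3 [4-(methoxymethoxy)phenyl]boronic acid
Product: 4 methyl 3-formyl-2-hydroxy-4-[4-(methoxymethoxy)phenyl]benzoate
Conditions: Pd(dppf)Cl2 (cat.), K2CO3, 1,4-dioxane/H2O, 80 °C
Reagents that add atoms: none
Why: The Suzuki–Miyaura coupling should take place at the C–Br bond, which is activated by the ortho formyl group, and tolerates the free phenol, the aldehyde and the ester.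

Step 3
Reactants: 4 methyl 3-formyl-2-hydroxy-4-[4-(methoxymethoxy)phenyl]benzoate
Product: 5 methyl 3-formyl-4-[4-(methoxymethoxy)phenyl]-2-{[(trifluoromethyl)sulfonyl]oxy}benzoate
Conditions: Tf2O, pyridine, CH2Cl2, 0 °C
Reagents that add atoms: trifluoromethanesulfonic anhydride, O=S(=O)(OS(=O)(=O)C(F)(F)F)C(F)(F)F
Why: O-Sulfonylation of the only free hydroxyl group (aryl triflate formation) turns it into a leaving group for cross-coupling.

Step 4
Reactants: 5 methyl 3-formyl-4-[4-(methoxymethoxy)phenyl]-2-{[(trifluoromethyl)sulfonyl]oxy}benzoate; 6 1-ethynyl-4-(methoxymethoxy)benzene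
Product: 7 methyl 3-formyl-4-[4-(methoxymethoxy)phenyl]-2-{[4-(methoxymethoxy)phenyl]ethynyl}benzoate
Conditions: PdCl2(PPh3)2 (cat.), CuI (cat.), Et3N, DMF, 60 °C
Reagents that add atoms: none
Why: The Sonogashira coupling of the aryl triflate should be fast because the two ortho carbonyl groups favour oxidative addition.

Step 5
Reactants: 7 methyl 3-formyl-4-[4-(methoxymethoxy)phenyl]-2-{[4-(methoxymethoxy)phenyl]ethynyl}benzoate; 8 ethyl (2E)-4-(diethoxyphosphoryl)but-2-enoate
Product: 9 ethyl (2E,4E)-5-{3-(methoxycarbonyl)-6-[4-(methoxymethoxy)phenyl]-2-{[4-(methoxymethoxy)phenyl]ethynyl}phenyl}penta-2,4-dienoate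
Conditions: LiN(SiMe3)2, THF, −78 °C to rt
Reagents that add atoms: none
Why: The vinylogous Horner–Wadsworth–Emmons olefination attacks only the aldehyde and should give the (2E,4E)-dienoate, as is usual for stabilised phosphonate anions.

Step 6
Reactants: 9 ethyl (2E,4E)-5-{3-(methoxycarbonyl)-6-[4-(methoxymethoxy)phenyl]-2-{[4-(methoxymethoxy)phenyl]ethynyl}phenyl}penta-2,4-dienoate; 10 1-bromo-4-(methoxymethoxy)benzene; 11 phenyl vinyl sulfoxide (racemic)
Product: 15 methyl 3-{(4-hydroxyphenyl)[4-(methoxymethoxy)phenyl]methyl}-4-[4-(methoxymethoxy)phenyl]-2-{[4-(methoxymethoxy)phenyl]ethynyl}benzoate (racemic), via Grignard reagent 12 (not isolated), via vinylketene silyl acetal 13 (not isolated), via sulfinyl cycloadduct 14 (not isolated)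
Conditions: 10, Mg, THF; CuBr·SMe2 (10 mol %), Me3SiCl, 9, THF, −78 to −30 °C; pentane, filtration; 11, toluene, 80 then 110 °C; AcOH, H2O, THF, rt
Reagents that add atoms: magnesium, [Mg], and chlorotrimethylsilane, C[Si](C)(C)Cl (both stay only in the intermediates 12 to 14, not in 15)
Why: The copper-catalysed 1,6-conjugate addition of Grignard reagent 12 to dienoate 9, with O-silylation of the dienolate by Me3SiCl, should make the (3E)-vinylketene silyl acetal 13 in the flask and set the triarylmethane carbon as a racemate (this centre ceases to be stereogenic in 17). Diene 13 then undergoes a thermal intermolecular Diels–Alder reaction with phenyl vinyl sulfoxide 11, which closes the six-membered carbocycle by a concerted, asynchronous [4+2] cycloaddition joining the acetal carbon and the former γ-carbon of the dienoate to the two vinyl carbons. Syn-elimination of benzenesulfenic acid from 14, loss of ethanol and hydrolysis of the silyl ether aromatise the ring to the phenol, so the ring stereocentres of 14 are of no consequence. The closest known reaction types are the 1,6-addition of organocopper reagents to 2,4-dienoates with silyl trapping and the aromatic annulation of 1-alkoxy-1-silyloxy-1,3-dienes with vinyl sulfoxides as acetylene equivalents. The step needs 1,6- over 1,4-selectivity, which the twisted, non-conjugating 2,6-disubstituted ring A and the extended conjugation of the dienolate should secure, and an (E) double bond at the diene terminus, which follows from the s-trans dienoate. The orientation of the dienophile is irrelevant because both of its carbons end as ring CH groups.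

Step 7
Reactants: 15 methyl 3-{(4-hydroxyphenyl)[4-(methoxymethoxy)phenyl]methyl}-4-[4-(methoxymethoxy)phenyl]-2-{[4-(methoxymethoxy)phenyl]ethynyl}benzoate (racemic)
Product: 16 4-{[3-(hydroxymethyl)-6-[4-(methoxymethoxy)phenyl]-2-{[4-(methoxymethoxy)phenyl]ethynyl}phenyl][4-(methoxymethoxy)phenyl]methyl}phenol (racemic)
Conditions: i-Bu2AlH (5 equiv), CH2Cl2, −78 to 0 °C; aq. potassium sodium tartrate
Reagents that add atoms: none
Why: Diisobutylaluminium hydride reduces the methyl benzoate to the benzylic alcohol at low temperature (ester reduction), while the diarylalkyne, the MOM ethers and the triarylmethane are inert to it.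

Step 8
Reactants: 16 4-{[3-(hydroxymethyl)-6-[4-(methoxymethoxy)phenyl]-2-{[4-(methoxymethoxy)phenyl]ethynyl}phenyl][4-(methoxymethoxy)phenyl]methyl}phenol (racemic)
Product: 17 4,4'-{[3-(hydroxymethyl)-6-(4-hydroxyphenyl)-2-[(4-hydroxyphenyl)ethynyl]phenyl]methylene}diphenol
Conditions: HCl, MeOH, 40 °C
Reagents that add atoms: none
Why: Acid-catalysed acetal exchange with methanol removes the three MOM groups (acetal cleavage), and the triarylmethane, which has no leaving group on the central carbon, cannot ionise under these conditions.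

Step 9
Reactants: 17 4,4'-{[3-(hydroxymethyl)-6-(4-hydroxyphenyl)-2-[(4-hydroxyphenyl)ethynyl]phenyl]methylene}diphenol
Product: 18 selaginellin, 4-{[3-(hydroxymethyl)-6-(4-hydroxyphenyl)-2-[(4-hydroxyphenyl)ethynyl]phenyl](4-hydroxyphenyl)methylene}cyclohexa-2,5-dien-1-one
Conditions: DDQ (1 equiv), 1,4-dioxane, rt
Reagents that add atoms: none
Why: DDQ abstracts the hydride of the central C–H bond, the cation being stabilised by two para-hydroxyphenyl rings, and loss of a phenolic proton should give the quinone methide (dehydrogenation of a leuco triarylmethane).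

Compound list
1 | methyl 4-bromo-2-hydroxybenzoate | COC(=O)c1ccc(Br)cc1O | starting material
2 | methyl 4-bromo-3-formyl-2-hydroxybenzoate | COC(=O)c1ccc(Br)c(C=O)c1O | intermediate
3 | [4-(methoxymethoxy)phenyl]boronic acid | COCOc1ccc(B(O)O)cc1 | starting material
4 | methyl 3-formyl-2-hydroxy-4-[4-(methoxymethoxy)phenyl]benzoate | COC(=O)c1ccc(-c2ccc(OCOC)cc2)c(C=O)c1O | intermediate
5 | methyl 3-formyl-4-[4-(methoxymethoxy)phenyl]-2-{[(trifluoromethyl)sulfonyl]oxy}benzoate | COC(=O)c1ccc(-c2ccc(OCOC)cc2)c(C=O)c1OS(=O)(=O)C(F)(F)F | intermediate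
6 | 1-ethynyl-4-(methoxymethoxy)benzene | C#Cc1ccc(OCOC)cc1 | starting material
7 | methyl 3-formyl-4-[4-(methoxymethoxy)phenyl]-2-{[4-(methoxymethoxy)phenyl]ethynyl}benzoate | COC(=O)c1ccc(-c2ccc(OCOC)cc2)c(C=O)c1C#Cc1ccc(OCOC)cc1 | intermediate
8 | ethyl (2E)-4-(diethoxyphosphoryl)but-2-enoate | CCOC(=O)/C=C/CP(=O)(OCC)OCC | starting material
9 | ethyl (2E,4E)-5-{3-(methoxycarbonyl)-6-[4-(methoxymethoxy)phenyl]-2-{[4-(methoxymethoxy)phenyl]ethynyl}phenyl}penta-2,4-dienoate | CCOC(=O)/C=C/C=C/c1c(-c2ccc(OCOC)cc2)ccc(C(=O)OC)c1C#Cc1ccc(OCOC)cc1 | intermediate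
10 | 1-bromo-4-(methoxymethoxy)benzene | COCOc1ccc(Br)cc1 | starting material
11 | phenyl vinyl sulfoxide (racemic) | C=CS(=O)c1ccccc1 | starting material
12 | [4-(methoxymethoxy)phenyl]magnesium bromide | COCOc1ccc([Mg]Br)cc1 | intermediate
13 | methyl 3-{(2E)-5-ethoxy-1-[4-(methoxymethoxy)phenyl]-5-[(trimethylsilyl)oxy]penta-2,4-dien-1-yl}-4-[4-(methoxymethoxy)phenyl]-2-{[4-(methoxymethoxy)phenyl]ethynyl}benzoate (racemic; ketene acetal geometry not defined) | CCOC(O[Si](C)(C)C)=C/C=C/C(c1ccc(OCOC)cc1)c1c(-c2ccc(OCOC)cc2)ccc(C(=O)OC)c1C#Cc1ccc(OCOC)cc1 | intermediate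
14 | methyl 3-{[4-ethoxy-5-(phenylsulfinyl)-4-[(trimethylsilyl)oxy]cyclohex-2-en-1-yl][4-(methoxymethoxy)phenyl]methyl}-4-[4-(methoxymethoxy)phenyl]-2-{[4-(methoxymethoxy)phenyl]ethynyl}benzoate (mixture of diastereomers) | CCOC1(O[Si](C)(C)C)C=CC(C(c2ccc(OCOC)cc2)c2c(-c3ccc(OCOC)cc3)ccc(C(=O)OC)c2C#Cc2ccc(OCOC)cc2)CC1S(=O)c1ccccc1 | intermediate
15 | methyl 3-{(4-hydroxyphenyl)[4-(methoxymethoxy)phenyl]methyl}-4-[4-(methoxymethoxy)phenyl]-2-{[4-(methoxymethoxy)phenyl]ethynyl}benzoate (racemic) | COC(=O)c1ccc(-c2ccc(OCOC)cc2)c(C(c2ccc(O)cc2)c2ccc(OCOC)cc2)c1C#Cc1ccc(OCOC)cc1 | intermediate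
16 | 4-{[3-(hydroxymethyl)-6-[4-(methoxymethoxy)phenyl]-2-{[4-(methoxymethoxy)phenyl]ethynyl}phenyl][4-(methoxymethoxy)phenyl]methyl}phenol (racemic) | OCc1ccc(-c2ccc(OCOC)cc2)c(C(c2ccc(O)cc2)c2ccc(OCOC)cc2)c1C#Cc1ccc(OCOC)cc1 | intermediate
17 | 4,4'-{[3-(hydroxymethyl)-6-(4-hydroxyphenyl)-2-[(4-hydroxyphenyl)ethynyl]phenyl]methylene}diphenol | OCc1ccc(-c2ccc(O)cc2)c(C(c2ccc(O)cc2)c2ccc(O)cc2)c1C#Cc1ccc(O)cc1 | intermediate
18 | selaginellin | O=C1C=CC(=C(c2ccc(O)cc2)c2c(-c3ccc(O)cc3)ccc(CO)c2C#Cc2ccc(O)cc2)C=C1 | target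

Total step count: 9. Longest linear sequence: 9 steps (1 to 18).

Steps most likely to fail

Step 6. The conjugate addition may take the 1,4 course or stall at the hindered δ-carbon, and the ketene acetal may be protonated before it cycloadds. The fallback builds the same diene by carbocation chemistry and sets out from aldehyde 7. Grignard reagent 12 (THF, −78 °C) adds to the aldehyde to give methyl 3-{hydroxy[4-(methoxymethoxy)phenyl]methyl}-4-[4-(methoxymethoxy)phenyl]-2-{[4-(methoxymethoxy)phenyl]ethynyl}benzoate F1. Ionisation with BF3·OEt2 in CH2Cl2 at −78 °C and capture of the benzhydryl cation by (vinyloxy)trimethylsilane (Mukaiyama-type SN1 alkylation) gives the 3,3-diarylpropanal F2. Knoevenagel–Doebner condensation with malonic acid in Et3N at 90 °C gives the (3E)-pent-3-enoic acid F3 with the double bond already in place. Deprotonation at the α-carbon with lithium diisopropylamide (2.2 equiv) and Me3SiCl in THF at −78 °C gives the bis(trimethylsilyl) ketene acetal F4 without touching that double bond. Cycloaddition with 11 in toluene (80 then 110 °C) gives the sulfinyl cycloadduct F5, which after sulfoxide elimination and aqueous acetic acid returns to the route at phenol 15.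

Step 1. Formylation may be slow or incomplete at a position flanked by hydroxyl and bromine on an electron-poor phenol. The fallback uses directed metalation and sets out from 1. MOMCl and i-Pr2NEt in CH2Cl2 give methyl 4-bromo-2-(methoxymethoxy)benzoate F6. Magnesiation between the MOM ether and bromine with TMPMgCl·LiCl in THF at −40 °C, then DMF, gives methyl 4-bromo-3-formyl-2-(methoxymethoxy)benzoate F7. HCl in MeOH at rt removes the MOM group and returns to the route at 2.

Step 9. Over-oxidation or oxidative coupling of the electron-rich tetraphenol may compete with hydride abstraction. The fallback swaps oxidation and deprotection and sets out from 16, where only the ring made in step 6 carries a free hydroxyl group. DDQ in 1,4-dioxane at rt gives the tris-MOM quinone methide 4-{[3-(hydroxymethyl)-6-[4-(methoxymethoxy)phenyl]-2-{[4-(methoxymethoxy)phenyl]ethynyl}phenyl][4-(methoxymethoxy)phenyl]methylene}cyclohexa-2,5-dien-1-one F8. HCl in MeOH at rt, then neutralisation, removes the MOM groups and returns to the route at 18.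

Further compounds
F1 | step 6 | methyl 3-{hydroxy[4-(methoxymethoxy)phenyl]methyl}-4-[4-(methoxymethoxy)phenyl]-2-{[4-(methoxymethoxy)phenyl]ethynyl}benzoate (racemic) | COC(=O)c1ccc(-c2ccc(OCOC)cc2)c(C(O)c2ccc(OCOC)cc2)c1C#Cc1ccc(OCOC)cc1
F2 | step 6 | methyl 4-[4-(methoxymethoxy)phenyl]-2-{[4-(methoxymethoxy)phenyl]ethynyl}-3-{1-[4-(methoxymethoxy)phenyl]-3-oxopropyl}benzoate (racemic) | COC(=O)c1ccc(-c2ccc(OCOC)cc2)c(C(CC=O)c2ccc(OCOC)cc2)c1C#Cc1ccc(OCOC)cc1
F3 | step 6 | (3E)-5-{3-(methoxycarbonyl)-6-[4-(methoxymethoxy)phenyl]-2-{[4-(methoxymethoxy)phenyl]ethynyl}phenyl}-5-[4-(methoxymethoxy)phenyl]pent-3-enoic acid (racemic) | COC(=O)c1ccc(-c2ccc(OCOC)cc2)c(C(/C=C/CC(=O)O)c2ccc(OCOC)cc2)c1C#Cc1ccc(OCOC)cc1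
F4 | step 6 | bis(trimethylsilyl) ketene acetal of F3 (racemic) | C[Si](C)(C)OC(O[Si](C)(C)C)=C/C=C/C(c1ccc(OCOC)cc1)c1c(-c2ccc(OCOC)cc2)ccc(C(=O)OC)c1C#Cc1ccc(OCOC)cc1
F5 | step 6 | cycloadduct of F4 and 11 (mixture of diastereomers) | C[Si](C)(C)OC1(O[Si](C)(C)C)C=CC(C(c2ccc(OCOC)cc2)c2c(-c3ccc(OCOC)cc3)ccc(C(=O)OC)c2C#Cc2ccc(OCOC)cc2)CC1S(=O)c1ccccc1
F6 | step 1 | methyl 4-bromo-2-(methoxymethoxy)benzoate | COCOc1cc(Br)ccc1C(=O)OC
F7 | step 1 | methyl 4-bromo-3-formyl-2-(methoxymethoxy)benzoate | COCOc1c(C=O)c(Br)ccc1C(=O)OC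
F8 | step 9 | 4-{[3-(hydroxymethyl)-6-[4-(methoxymethoxy)phenyl]-2-{[4-(methoxymethoxy)phenyl]ethynyl}phenyl][4-(methoxymethoxy)phenyl]methylene}cyclohexa-2,5-dien-1-one | O=C1C=CC(=C(c2ccc(OCOC)cc2)c2c(-c3ccc(OCOC)cc3)ccc(CO)c2C#Cc2ccc(OCOC)cc2)C=C1
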